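(The numbers are assumed; the result is computed.)

The ratio of solubility to charge, 14 mM over 29 mM, is 48.3%, so in this flask crystals form once dissolved product passes that share of the substrate charged. My decision for the next run hangs on this ratio: does the sample at 10 min need a filter and a weighing of crystals, or will a plain reading of the solution do?

substrate 29 mM; coupling partner 52.2 mM; time 10 min

- the product and crystals together standing at 10 min, as a percentage of the substrate charged
- concentration of product in solution at 10 min, in percent of saturation

    substrate + coupling partner → intermediate B (k1 = 0.020 L mol⁻¹ s⁻¹)
    coupling partner + intermediate A → product (k2 = 0.097 L mol⁻¹ s⁻¹)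
    intermediate C → intermediate D (k3 = 0.016 s⁻¹)
    crystals ⇌ product, rate k4*(cs4 - [product]) while solid is left; crystals form when [product] > cs4 (cs4 = 14 mM, k4 = 0.066 s⁻¹)
    substrate → intermediate A (k5 = 7.3 × 10⁻⁴ s⁻¹)
    intermediate D ⇌ intermediate E (K6 = 0.75, k6 = 0.0023 s⁻¹)
    coupling partner + intermediate B → intermediate C (k7 = 0.027 L mol⁻¹ s⁻¹)

I count turnovers. A turnover count, n, is a first-order rate constant multiplied by the time, so it tells how many lifetimes a species has had. Substrate leaves by two paths: by itself to intermediate A, and with the coupling partner to intermediate B. If I hold the partner at its charge, both paths are pseudo-first-order and together run at 0.106 min⁻¹, which gives substrate n = 1.06. Intermediate A reacts with the partner to give product at 0.304 min⁻¹, so it has n = 3.04. A share 41.1% of the substrate enters the path through intermediate A, and two first-order steps in a row at these rates complete a fraction 0.495 of that chain. The share times that fraction, the turnover yield 20.4%, is the product I expect, as a percentage of the substrate charged. It is less than the 48.3% needed for crystals, and in solution it comes to 42.3% of saturation, so I leave the filter off and keep the charge.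

The forecast gives 19.5% (range 17.5% to 21.5%) and 40% of saturation (range 36% to 45%), on the grounds that “no crystals form and the product stays in solution”. My yield stands higher than its central value, but inside its range.

The simulation gives 18.5% and 38.3% of saturation, with crystals at 0%.

The turnover yield stands 1.9 percentage points above the simulated value, and at 10.0 min the coupling partner reads 65.3% of its charge, not the full charge I held. The neighbouring flask has the same charge, read at 4.0 min. There substrate has n = 0.426 and intermediate A has n = 1.22, so the turnover yield is 6.38%. The simulation of that flask reads 5.91%, with the coupling partner at 84.5% of its charge.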